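Assumption: the target has no stereocentre, and each alkene ends in two identical methyl groups. It is therefore achiral, and no enantiomer or alkene geometry has to be controlled.

**Retrosynthetic overview**
- Cut the C(=O)–C1' bond to ring B. The carbonyl carbon and C1' (meta to the ring-B OH, a 1,4-dioxygen relationship) are both acceptor carbons, so the ring-A carbonyl carbon must act as an acyl anion. The partners are 2,6-dihydroxy-4-methoxy-3,5-diprenylbenzaldehyde (formyl C–H turned into a chelated acylpalladium) and 3-iodophenol.
- That aldehyde comes from selective 4-O-methylation of the 2,4,6-triol. This is done before ring B arrives, so no fourth phenol competes.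
- The triol comes from double C-prenylation of 2,4,6-trihydroxybenzaldehyde; the formyl group blocks C1.
- No ring is formed: rings A and B are both bought as benzenes. There are no protecting groups and three steps.

**Route**

Step 1
Reactants: 1 2,4,6-trihydroxybenzaldehyde; 2 prenyl bromide (1-bromo-3-methylbut-2-ene)
Product: 3 2,4,6-trihydroxy-3,5-bis(3-methylbut-2-en-1-yl)benzaldehyde
Conditions: 2 (2.2 equiv), KOH (2.2 equiv), H2O, 0 °C to rt; then 1 M HCl
Reagents that add atoms: prenyl bromide (2), CC(C)=CCBr
Why: Phenolate C-alkylation (SN2) of an acylphloroglucinol, in which water solvates the phenolate oxygens so the soft allylic bromide attacks carbon, the formyl group blocks C1 so only C3 and C5 react, and limiting 2 holds back geminal over-prenylation; no stereocentre is formed.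

Step 2
Reactants: 3 2,4,6-trihydroxy-3,5-bis(3-methylbut-2-en-1-yl)benzaldehyde; 4 dimethyl sulfate
Product: 5 2,6-dihydroxy-4-methoxy-3,5-bis(3-methylbut-2-en-1-yl)benzaldehyde
Conditions: 4 (1.0 equiv), K2CO3 (1.0 equiv), acetone, rt to 40 °C
Reagents that add atoms: dimethyl sulfate (4), COS(=O)(=O)OC
Why: Williamson-type O-methylation, in which the 4-OH (para to the formyl group and outside its hydrogen-bond chelate) is the most acidic phenol, so one equivalent of weak base and one equivalent of a hard methylating agent take it selectively and avoid C-methylation; no stereocentre is formed.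

Step 3
Reactants: 5 2,6-dihydroxy-4-methoxy-3,5-bis(3-methylbut-2-en-1-yl)benzaldehyde; 6 3-iodophenol
Product: 8 [2,6-dihydroxy-4-methoxy-3,5-bis(3-methylbut-2-en-1-yl)phenyl](3-hydroxyphenyl)methanone (target), via acyl(aryl)palladium chelate 7 (not isolated)
Conditions: 6 (1.3 equiv), PdCl2 (5 mol %), LiCl (20 mol %), Na2CO3 (3 equiv), degassed DMF, N2, 100 °C; then dilute HCl work-up
Reagents that add atoms: 3-iodophenol (6), Oc1cccc(I)c1
Why: Miura-type palladium-catalysed formyl C–H arylation of a salicylaldehyde, in which zerovalent palladium inserts into the C–I bond of 6, the more acidic ring-A phenolate of 5 binds the arylpalladium and steers cleavage of the neighbouring formyl C–H to the five-membered chelate 7, where the normally electrophilic carbonyl carbon is a carbon-bound acyl ligand (an acyl anion equivalent) that reductive elimination joins to the equally electrophilic former C–I carbon, while the chelate blocks decarbonylation and the trisubstituted prenyl alkenes insert too slowly to compete; no stereocentre is formed.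

**Compound list**
1 | 2,4,6-trihydroxybenzaldehyde | O=Cc1c(O)cc(O)cc1O | starting material
2 | prenyl bromide (1-bromo-3-methylbut-2-ene) | CC(C)=CCBr | starting material
3 | 2,4,6-trihydroxy-3,5-bis(3-methylbut-2-en-1-yl)benzaldehyde | O=Cc1c(O)c(CC=C(C)C)c(O)c(CC=C(C)C)c1O | intermediate
4 | dimethyl sulfate | COS(=O)(=O)OC | starting material
5 | 2,6-dihydroxy-4-methoxy-3,5-bis(3-methylbut-2-en-1-yl)benzaldehyde | COc1c(CC=C(C)C)c(O)c(C=O)c(O)c1CC=C(C)C | intermediate
6 | 3-iodophenol | Oc1cccc(I)c1 | starting material
7 | five-membered C,O-chelate of divalent palladium: Pd bound to the ring-A acyl carbon, to the 2-phenolate oxygen and to C1 of a 3-hydroxyphenyl group (further chloride or DMF ligands omitted) | O=C1[Pd](c2cccc(O)c2)Oc2c(CC=C(C)C)c(OC)c(CC=C(C)C)c(O)c12 | intermediate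
8 | [2,6-dihydroxy-4-methoxy-3,5-bis(3-methylbut-2-en-1-yl)phenyl](3-hydroxyphenyl)methanone (achiral) | COc1c(CC=C(C)C)c(O)c(C(=O)c2cccc(O)c2)c(O)c1CC=C(C)C | target

**Step count**
Total step count: 3. Longest linear sequence: 3 (1 to 3 to 5 to 8).

**Steps most likely to fail, with fallbacks**

Highest risk, step 3. The arylpalladium phenolate sits next to an ortho-prenyl group as well as the formyl group, so oxypalladation or Heck side reactions may compete. The doubly deprotonated, hindered aldehyde or the free OH of 6 may also slow the coupling.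
- The fallback sets out from 5 and comes back at 8. It swaps the chelated acylpalladium for a preformed nitrogen-based acyl anion equivalent.
- Compound 5 is protected (MOMCl, iPr2NEt, CH2Cl2) as 4-methoxy-2,6-bis(methoxymethoxy)-3,5-bis(3-methylbut-2-en-1-yl)benzaldehyde F1.
- F1 is condensed with tert-butylhydrazine hydrochloride and NaOAc in EtOH to its (E)-N-tert-butylhydrazone F2.
- The C-nucleophilic anion of F2 is coupled with 1-bromo-3-(methoxymethoxy)benzene F3, made from 3-bromophenol with MOMCl and iPr2NEt. Conditions are Pd(OAc)2, DPEphos, NaOtBu, toluene, 80 °C.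
- This gives the racemic diarylmethyl tert-butyl azo compound F4, which tautomerises in the basic medium to the diaryl ketone N-tert-butylhydrazone F5.
- HCl in aqueous MeOH at 40 °C then hydrolyses the hydrazone and all three MOM ethers to 8.

Second, step 1. Prenyl bromide can O-alkylate, stop at the monoprenyl stage, or over-alkylate to dearomatised geminal diprenyl products.
- The fallback sets out from 1 and comes back at 5, bypassing 3. It replaces direct C-alkylation by sigmatropic delivery of the side chains.
- Compound 1 is first mono-methylated (Me2SO4 1 equiv, K2CO3, acetone) to 2,6-dihydroxy-4-methoxybenzaldehyde F6.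
- F6 is bis-O-allylated (allyl bromide, K2CO3, DMF) to 2,6-bis(allyloxy)-4-methoxybenzaldehyde F7.
- A double aromatic Claisen rearrangement (N,N-diethylaniline, 200 °C) can only deliver the allyl groups to the free C3 and C5. It gives 3,5-diallyl-2,6-dihydroxy-4-methoxybenzaldehyde F8.
- Cross metathesis with 2-methylbut-2-ene (second-generation Grubbs catalyst, CH2Cl2, 40 °C) converts both allyl groups into prenyl groups, giving 5.

Third, step 2. The 4-OH lies between two prenyl groups, so some 2-O-methyl or dimethyl ether may form.
- The fallback sets out from 3 and comes back at 5. It replaces kinetic selection among three phenols by chelation-controlled deprotection.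
- Compound 3 is exhaustively methylated (excess Me2SO4, K2CO3, acetone, reflux) to 2,4,6-trimethoxy-3,5-bis(3-methylbut-2-en-1-yl)benzaldehyde F9.
- MgI2 etherate (2.5 equiv, toluene/Et2O, 60 to 80 °C) then cleaves only the two methyl ethers that can chelate magnesium together with the formyl oxygen. The 4-OMe and the prenyl groups are left intact, giving 5.

**Further compounds**
F1 | step 3 | 4-methoxy-2,6-bis(methoxymethoxy)-3,5-bis(3-methylbut-2-en-1-yl)benzaldehyde | O=Cc1c(OCOC)c(CC=C(C)C)c(OC)c(CC=C(C)C)c1OCOC
F2 | step 3 | (E)-N-tert-butylhydrazone of F1 | CC(C)(C)N/N=C/c1c(OCOC)c(CC=C(C)C)c(OC)c(CC=C(C)C)c1OCOC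
F3 | step 3 | 1-bromo-3-(methoxymethoxy)benzene | COCOc1cccc(Br)c1
F4 | step 3 | (E)-tert-butyl{[4-methoxy-2,6-bis(methoxymethoxy)-3,5-bis(3-methylbut-2-en-1-yl)phenyl][3-(methoxymethoxy)phenyl]methyl}diazene (racemic) | COCOc1cccc(c1)C(/N=N/C(C)(C)C)c1c(OCOC)c(CC=C(C)C)c(OC)c(CC=C(C)C)c1OCOC
F5 | step 3 | N-tert-butylhydrazone of [4-methoxy-2,6-bis(methoxymethoxy)-3,5-bis(3-methylbut-2-en-1-yl)phenyl][3-(methoxymethoxy)phenyl]methanone (C=N geometry of no consequence) | COCOc1cccc(c1)C(=NNC(C)(C)C)c1c(OCOC)c(CC=C(C)C)c(OC)c(CC=C(C)C)c1OCOC
F6 | step 1 | 2,6-dihydroxy-4-methoxybenzaldehyde | COc1cc(O)c(C=O)c(O)c1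
F7 | step 1 | 2,6-bis(allyloxy)-4-methoxybenzaldehyde | COc1cc(OCC=C)c(C=O)c(OCC=C)c1
F8 | step 1 | 3,5-diallyl-2,6-dihydroxy-4-methoxybenzaldehyde | COc1c(CC=C)c(O)c(C=O)c(O)c1CC=C
F9 | step 2 | 2,4,6-trimethoxy-3,5-bis(3-methylbut-2-en-1-yl)benzaldehyde | COc1c(CC=C(C)C)c(OC)c(C=O)c(OC)c1CC=C(C)C
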